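The seven-membered enone is disconnected at its acyl–vinyl bond C8–C9 (daucane numbering, see remark). Because O-6 lies γ to the C-9 carbonyl across the C7=C8 double bond of the cycloheptenone, the C-9 acyl carbon and O-6 are stored together as a δ-lactone, trans-fused to the fully substituted cyclopentane, that carries a (Z)-2-iodopropenyl arm on C-6. Iodine–lithium exchange lets C-8 attack the lactone carbonyl; the resulting 8-oxabicyclo[3.2.1]octene hemiketal collapses, so one operation forms C8–C9, closes the carbocycle, sets the enone and frees O-6 for the aroyl ester. The lactone comes from 3-ethoxycyclopentenone by aldol, Stork–Danheiser transposition and two α′-alkylations.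

Key step: step 12

Remark (locants): C-1 = methyl-bearing ring-fusion carbon, C-2 = acetoxy carbon, C-3 = ring CH2, C-4 = isopropyl carbinol carbon, C-5 = ring-fusion CH, C-6 = aroyloxy carbon, C-7 = alkene CH, C-8 = alkene C(CH3), C-9 = ketone carbon, C-10 = CH2; α is the face of H-5, β the face of the C-1 methyl.
Assumption: the (S,S)-phosphoramide of step 4 is taken to expose the Si face of the aldehyde; if its sense is the reverse, the (R,R)-catalyst is used.

Step 1
Reactants: 1 but-2-yn-1-ol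
Product: 2 (2Z)-3-iodobut-2-en-1-ol
Conditions: Red-Al, THF, 0 °C → rt; then I2, −78 → 0 °C
Reagents that add atoms: iodine, II
Why: Hydroxyl-directed trans-hydroalumination of the propargylic alcohol places aluminium on C-3, and iodinolysis with retention should give the (Z)-iodoalkene (hydroalumination–iodination).

Step 2
Reactants: 2 (2Z)-3-iodobut-2-en-1-ol
Product: 3 (2Z)-3-iodobut-2-enal
Conditions: activated MnO2, CH2Cl2, rt, dark; used as a solution
Reagents that add atoms: none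
Why: Allylic alcohol oxidation with MnO2 is neutral and should leave the Z-iodoalkene untouched.

Step 3
Reactants: 4 3-ethoxycyclopent-2-en-1-one
Product: 5 1-ethoxy-3-(trimethylsilyloxy)cyclopenta-1,3-diene
Conditions: LDA, THF, −78 °C; TMSCl; pentane filtration, kept cold and used at once
Reagents that add atoms: chlorotrimethylsilane, C[Si](C)(C)Cl
Why: Kinetic deprotonation of the vinylogous ester occurs at the α′-CH2 and O-silylation traps the cross-conjugated enolate (silyl enol ether formation).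

Step 4
Reactants: 5 1-ethoxy-3-(trimethylsilyloxy)cyclopenta-1,3-diene, 3 (2Z)-3-iodobut-2-enal
Product: 7 (5R)-3-ethoxy-5-[(1S,2Z)-1-hydroxy-3-iodobut-2-en-1-yl]cyclopent-2-en-1-one, via trichlorosilyl dienolate 6 (not isolated)
Conditions: SiCl4, Hg(OAc)2 (1 mol %), CH2Cl2, 0 °C → rt, volatiles removed; then 3, (S,S)-N,N′-dimethyl-1,2-diphenylethane-1,2-diamine-derived piperidinophosphoramide (10 mol %), CH2Cl2, −78 °C; aq. NaHCO3
Reagents that add atoms: none
Why: Lewis-base-catalysed aldol addition of a trichlorosilyl enolate: the ring-locked E-enolate reacts through a closed chair-like transition state at hexacoordinate silicon, which should give the anti aldol (C-5/C-6), while the chiral phosphoramide selects the aldehyde face and so sets (5R,1′S).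

Step 5
Reactants: 7 (5R)-3-ethoxy-5-[(1S,2Z)-1-hydroxy-3-iodobut-2-en-1-yl]cyclopent-2-en-1-one
Product: 9 (4S)-4-[(1S,2Z)-1-hydroxy-3-iodobut-2-en-1-yl]-3-(propan-2-yl)cyclopent-2-en-1-one, via carbinol 8 (not isolated)
Conditions: i-PrMgCl, CeCl3, THF, −78 → 0 °C; then 1 M HCl, THF, 0 °C
Reagents that add atoms: isopropylmagnesium chloride, CC(C)[Mg]Cl; water, O
Why: Stork–Danheiser transposition: the weakly basic organocerium adds 1,2 to the vinylogous ester carbonyl without exchanging the alkenyl iodide, and acid hydrolysis of the enol ether with loss of water moves the carbonyl to C-2 and leaves isopropyl on sp2 C-4, with C-5 and C-6 untouched.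

Step 6
Reactants: 9 (4S)-4-[(1S,2Z)-1-hydroxy-3-iodobut-2-en-1-yl]-3-(propan-2-yl)cyclopent-2-en-1-one
Product: 10 (4S,5S)-4-[(1S,2Z)-1-hydroxy-3-iodobut-2-en-1-yl]-5-methyl-3-(propan-2-yl)cyclopent-2-en-1-one
Conditions: LDA (2.2 equiv), THF, −78 °C; MeI, −78 → −40 °C
Reagents that add atoms: iodomethane, CI
Why: The alkoxide/α′-enolate dianion is C-methylated at C-1 anti to the C-5 side chain (kinetic enolate alkylation); this centre is planarised again in step 7.

Step 7
Reactants: 10 (4S,5S)-4-[(1S,2Z)-1-hydroxy-3-iodobut-2-en-1-yl]-5-methyl-3-(propan-2-yl)cyclopent-2-en-1-one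
Product: 11 methyl 2-[(1S,5R)-5-[(1S,2Z)-1-hydroxy-3-iodobut-2-en-1-yl]-1-methyl-2-oxo-4-(propan-2-yl)cyclopent-3-en-1-yl]acetate
Conditions: LDA (2.2 equiv), THF/DMPU, −78 °C; BrCH2CO2Me, −78 → −30 °C
Reagents that add atoms: methyl bromoacetate, COC(=O)CBr
Why: Alkylation of the tetrasubstituted α′-enolate: the electrophile should enter anti to the adjacent C-5 substituent, so C-10 becomes trans and the methyl cis to C-6, which sets quaternary C-1 (S).

Step 8
Reactants: 11 methyl 2-[(1S,5R)-5-[(1S,2Z)-1-hydroxy-3-iodobut-2-en-1-yl]-1-methyl-2-oxo-4-(propan-2-yl)cyclopent-3-en-1-yl]acetate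
Product: 12 (1S,4aS,7aR)-1-[(1Z)-2-iodoprop-1-en-1-yl]-4a-methyl-7-(propan-2-yl)-4a,7a-dihydrocyclopenta[c]pyran-3,5(1H,4H)-dione
Conditions: PPTS (cat.), toluene, 4 Å MS, 60 °C
Reagents that add atoms: none
Why: Acid-catalysed lactonisation of the δ-hydroxy ester with removal of methanol; the trans ring fusion follows from the trans C-1/C-5 relationship set in step 7.

Step 9
Reactants: 12 (1S,4aS,7aR)-1-[(1Z)-2-iodoprop-1-en-1-yl]-4a-methyl-7-(propan-2-yl)-4a,7a-dihydrocyclopenta[c]pyran-3,5(1H,4H)-dione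
Product: 14 (1S,4aS,7R,7aR)-7-hydroxy-1-[(1Z)-2-iodoprop-1-en-1-yl]-4a-methyl-7-(propan-2-yl)-4a,6,7,7a-tetrahydrocyclopenta[c]pyran-3,5(1H,4H)-dione, via boronate 13 (not isolated)
Conditions: CuCl (10 mol %), SIMes·HCl (10 mol %), NaOt-Bu (20 mol %), B2pin2, MeOH, THF, rt; then NaBO3·4H2O, THF/H2O, rt
Reagents that add atoms: sodium perborate (written as the anhydrous dimeric salt), [Na+].[Na+].O[B-]1(O)OO[B-](O)(O)OO1
Why: Copper-catalysed conjugate borylation followed by C–B oxidation with retention: the copper–boryl species should add to C-4 from the α-face, opposite the axial C-1 methyl and the C-7 arm on C-6, so the tertiary hydroxyl ends α (4R in the locants of the remark).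

Step 10
Reactants: 14 (1S,4aS,7R,7aR)-7-hydroxy-1-[(1Z)-2-iodoprop-1-en-1-yl]-4a-methyl-7-(propan-2-yl)-4a,6,7,7a-tetrahydrocyclopenta[c]pyran-3,5(1H,4H)-dione
Product: 15 (1S,4aS,5S,7R,7aR)-5,7-dihydroxy-1-[(1Z)-2-iodoprop-1-en-1-yl]-4a-methyl-7-(propan-2-yl)hexahydrocyclopenta[c]pyran-3(1H)-one
Conditions: NaBH4, MeOH/THF, −40 °C
Reagents that add atoms: none
Why: Ketone reduction under steric approach control: hydride should attack C-2 from the α-face, opposite the adjacent axial angular methyl (as at C-17 of 17-oxo steroids), to give the β-alcohol (2S) while the lactone survives.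

Step 11
Reactants: 15 (1S,4aS,5S,7R,7aR)-5,7-dihydroxy-1-[(1Z)-2-iodoprop-1-en-1-yl]-4a-methyl-7-(propan-2-yl)hexahydrocyclopenta[c]pyran-3(1H)-one
Product: 16 (1S,4aS,5S,7R,7aR)-1-[(1Z)-2-iodoprop-1-en-1-yl]-4a-methyl-7-(propan-2-yl)-5,7-bis(triethylsilyloxy)hexahydrocyclopenta[c]pyran-3(1H)-one
Conditions: TESOTf, 2,6-lutidine, CH2Cl2, −78 → 0 °C
Reagents that add atoms: triethylsilyl trifluoromethanesulfonate, CC[Si](CC)(CC)OS(=O)(=O)C(F)(F)F
Why: Silyl triflate silylation of the secondary and the tertiary alcohol removes every acidic proton before the organolithium step.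

Step 12
Reactants: 16 (1S,4aS,5S,7R,7aR)-1-[(1Z)-2-iodoprop-1-en-1-yl]-4a-methyl-7-(propan-2-yl)-5,7-bis(triethylsilyloxy)hexahydrocyclopenta[c]pyran-3(1H)-one
Product: 19 (1S,3R,3aR,4R,8aS)-4-hydroxy-6,8a-dimethyl-3-(propan-2-yl)-1,3-bis(triethylsilyloxy)-2,3,3a,4,8,8a-hexahydroazulen-7(1H)-one, via vinyllithium 17 (not isolated), via lithium hemiketal alkoxide 18 (not isolated)
Conditions: t-BuLi (2.1 equiv), THF/Et2O, −100 → −78 °C; AcOH, −78 °C; aq. NaHCO3
Reagents that add atoms: none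
Why: Iodine–lithium exchange with retention of the Z geometry gives vinyllithium 17, whose C-8 adds to the lactone carbonyl C-9 to form the C8–C9 bond and the lithium hemiketal alkoxide 18, an 8-oxabicyclo[3.2.1]oct-6-ene, which collapses by C9–O6 cleavage to the cyclohept-2-enone and the C-6 alkoxide (net 1,4 O→C acyl transfer, six-membered lactone to seven-membered carbocycle). The closest known reaction type is the Parham-type cycloacylation, the halogen–lithium-exchange-initiated intramolecular acylation of alkenyl- and aryllithiums by esters. The new C–C bond closes the dihydrofuran ring of 18 in a 5-exo-trig mode and at the same time the carbocycle in a 7-exo-trig mode, the carbonyl oxygen being exocyclic in both. No stereocentre is created in 19 (C-9 ends sp2 and its transient configuration in 18 is dictated by the O-6 bridge), and C-1, C-2, C-4, C-5 and C-6 are not touched. The step needs exchange to outrun attack of t-BuLi on the lactone and carbonyl addition to outrun deprotonation at C-10; the very fast exchange at −100 °C, the Z-alkene together with the axial C6–C7 bond that hold C-8 next to C-9, and the absence of acidic protons should secure this. The bridged hemiketal alkoxide masks the new ketone until the cold acetic acid quench, so neither over-addition nor silyl migration to O-6 should intervene.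

Step 13
Reactants: 19 (1S,3R,3aR,4R,8aS)-4-hydroxy-6,8a-dimethyl-3-(propan-2-yl)-1,3-bis(triethylsilyloxy)-2,3,3a,4,8,8a-hexahydroazulen-7(1H)-one, 20 4-acetoxybenzoic acid
Product: 22 (1S,3R,3aR,4R,8aS)-1,3-dihydroxy-6,8a-dimethyl-7-oxo-3-(propan-2-yl)-1,2,3,3a,4,7,8,8a-octahydroazulen-4-yl 4-acetoxybenzoate, via bis-silyl ester 21 (not isolated)
Conditions: DCC, DMAP, CH2Cl2, 0 °C → rt; then HF·pyridine, THF/pyridine, 0 °C → rt
Reagents that add atoms: none
Why: Steglich esterification of the only free (secondary allylic) hydroxyl, then acidic fluoride should remove both triethylsilyl ethers without touching the aryl acetate, the aroyl ester or the enone.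

Step 14
Reactants: 22 (1S,3R,3aR,4R,8aS)-1,3-dihydroxy-6,8a-dimethyl-7-oxo-3-(propan-2-yl)-1,2,3,3a,4,7,8,8a-octahydroazulen-4-yl 4-acetoxybenzoate
Product: 23 (1S,3R,3aR,4R,8aS)-1-acetoxy-3-hydroxy-6,8a-dimethyl-7-oxo-3-(propan-2-yl)-1,2,3,3a,4,7,8,8a-octahydroazulen-4-yl 4-acetoxybenzoate
Conditions: Ac2O, pyridine, DMAP (cat.), CH2Cl2, 0 °C → rt
Reagents that add atoms: acetic anhydride, CC(=O)OC(C)=O
Why: DMAP-catalysed acetylation should be selective for the secondary C-2 alcohol, the tertiary C-4 alcohol being inert under these conditions.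

Step 15
Reactants: 23 (1S,3R,3aR,4R,8aS)-1-acetoxy-3-hydroxy-6,8a-dimethyl-7-oxo-3-(propan-2-yl)-1,2,3,3a,4,7,8,8a-octahydroazulen-4-yl 4-acetoxybenzoate
Product: 24 (1S,3R,3aR,4R,8aS)-1-acetoxy-3-hydroxy-6,8a-dimethyl-7-oxo-3-(propan-2-yl)-1,2,3,3a,4,7,8,8a-octahydroazulen-4-yl 4-hydroxybenzoate (CNP0087181.1)
Conditions: NH4OAc, MeOH/H2O, rt
Reagents that add atoms: none
Why: Chemoselective solvolysis of the aryl acetate (phenoxide leaving group) in the presence of the alkyl acetate and the aroyl ester should free the phenol.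

Compound list
1 | but-2-yn-1-ol | CC#CCO | starting material
2 | (2Z)-3-iodobut-2-en-1-ol | C/C(I)=C/CO | intermediate
3 | (2Z)-3-iodobut-2-enal | C/C(I)=C/C=O | intermediate
4 | 3-ethoxycyclopent-2-en-1-one | CCOC1=CC(=O)CC1 | starting material
5 | 1-ethoxy-3-(trimethylsilyloxy)cyclopenta-1,3-diene | CCOC1=CC(O[Si](C)(C)C)=CC1 | intermediate
6 | 1-ethoxy-3-(trichlorosilyloxy)cyclopenta-1,3-diene (formed in the flask) | CCOC1=CC(O[Si](Cl)(Cl)Cl)=CC1 | intermediate
7 | (5R)-3-ethoxy-5-[(1S,2Z)-1-hydroxy-3-iodobut-2-en-1-yl]cyclopent-2-en-1-one | O=C1C=C(OCC)C[C@@H]1[C@H](O)/C=C(/C)I | intermediate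
8 | (5R)-3-ethoxy-5-[(1S,2Z)-1-hydroxy-3-iodobut-2-en-1-yl]-1-(propan-2-yl)cyclopent-2-en-1-ol, either C-1 epimer (formed in the flask) | CCOC1=CC(O)(C(C)C)[C@@H]([C@H](O)/C=C(/C)I)C1 | intermediate
9 | (4S)-4-[(1S,2Z)-1-hydroxy-3-iodobut-2-en-1-yl]-3-(propan-2-yl)cyclopent-2-en-1-one | CC(C)C1=CC(=O)C[C@@H]1[C@H](O)/C=C(/C)I | intermediate
10 | (4S,5S)-4-[(1S,2Z)-1-hydroxy-3-iodobut-2-en-1-yl]-5-methyl-3-(propan-2-yl)cyclopent-2-en-1-one | CC(C)C1=CC(=O)[C@@H](C)[C@@H]1[C@H](O)/C=C(/C)I | intermediate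
11 | methyl 2-[(1S,5R)-5-[(1S,2Z)-1-hydroxy-3-iodobut-2-en-1-yl]-1-methyl-2-oxo-4-(propan-2-yl)cyclopent-3-en-1-yl]acetate | CC(C)C1=CC(=O)[C@@](C)(CC(=O)OC)[C@@H]1[C@H](O)/C=C(/C)I | intermediate
12 | (1S,4aS,7aR)-1-[(1Z)-2-iodoprop-1-en-1-yl]-4a-methyl-7-(propan-2-yl)-4a,7a-dihydrocyclopenta[c]pyran-3,5(1H,4H)-dione (trans-fused lactone enone) | CC(C)C1=CC(=O)[C@@]2(C)CC(=O)O[C@H](/C=C(/C)I)[C@H]12 | intermediate
13 | 7α-(pinacolboryl) ketone: (1S,4aS,7S,7aR)-1-[(1Z)-2-iodoprop-1-en-1-yl]-4a-methyl-7-(propan-2-yl)-7-(4,4,5,5-tetramethyl-1,3,2-dioxaborolan-2-yl)-4a,6,7,7a-tetrahydrocyclopenta[c]pyran-3,5(1H,4H)-dione (formed in the flask) | CC(C)[C@]1(B3OC(C)(C)C(C)(C)O3)CC(=O)[C@@]2(C)CC(=O)O[C@H](/C=C(/C)I)[C@H]12 | intermediate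
14 | (1S,4aS,7R,7aR)-7-hydroxy-1-[(1Z)-2-iodoprop-1-en-1-yl]-4a-methyl-7-(propan-2-yl)-4a,6,7,7a-tetrahydrocyclopenta[c]pyran-3,5(1H,4H)-dione | CC(C)[C@]1(O)CC(=O)[C@@]2(C)CC(=O)O[C@H](/C=C(/C)I)[C@H]12 | intermediate
15 | (1S,4aS,5S,7R,7aR)-5,7-dihydroxy-1-[(1Z)-2-iodoprop-1-en-1-yl]-4a-methyl-7-(propan-2-yl)hexahydrocyclopenta[c]pyran-3(1H)-one | CC(C)[C@]1(O)C[C@H](O)[C@@]2(C)CC(=O)O[C@H](/C=C(/C)I)[C@H]12 | intermediate
16 | (1S,4aS,5S,7R,7aR)-1-[(1Z)-2-iodoprop-1-en-1-yl]-4a-methyl-7-(propan-2-yl)-5,7-bis(triethylsilyloxy)hexahydrocyclopenta[c]pyran-3(1H)-one | CC(C)[C@]1(O[Si](CC)(CC)CC)C[C@H](O[Si](CC)(CC)CC)[C@@]2(C)CC(=O)O[C@H](/C=C(/C)I)[C@H]12 | intermediate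
17 | (Z)-vinyllithium from 16, lithium in place of iodine (formed in the flask) | CC(C)[C@]1(O[Si](CC)(CC)CC)C[C@H](O[Si](CC)(CC)CC)[C@@]2(C)CC(=O)O[C@H](/C=C(/C)[Li])[C@H]12 | intermediate
18 | lithium alkoxide of the bridged hemiketal, O-6 bonded to C-9 (8-oxabicyclo[3.2.1]oct-6-ene fused to the cyclopentane; formed in the flask) | [Li+].CC[Si](CC)(CC)O[C@H]1C[C@@](O[Si](CC)(CC)CC)(C(C)C)[C@H]2[C@H]3C=C(C)[C@@](O3)([O-])C[C@]12C | intermediate
19 | (1S,3R,3aR,4R,8aS)-4-hydroxy-6,8a-dimethyl-3-(propan-2-yl)-1,3-bis(triethylsilyloxy)-2,3,3a,4,8,8a-hexahydroazulen-7(1H)-one | CC[Si](CC)(CC)O[C@H]1C[C@@](O[Si](CC)(CC)CC)(C(C)C)[C@H]2[C@H](O)C=C(C)C(=O)C[C@]12C | intermediate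
20 | 4-acetoxybenzoic acid | CC(=O)Oc1ccc(cc1)C(=O)O | starting material
21 | (1S,3R,3aR,4R,8aS)-6,8a-dimethyl-7-oxo-3-(propan-2-yl)-1,3-bis(triethylsilyloxy)-1,2,3,3a,4,7,8,8a-octahydroazulen-4-yl 4-acetoxybenzoate (formed in the flask) | CC[Si](CC)(CC)O[C@H]1C[C@@](O[Si](CC)(CC)CC)(C(C)C)[C@H]2[C@H](OC(=O)c3ccc(OC(C)=O)cc3)C=C(C)C(=O)C[C@]12C | intermediate
22 | (1S,3R,3aR,4R,8aS)-1,3-dihydroxy-6,8a-dimethyl-7-oxo-3-(propan-2-yl)-1,2,3,3a,4,7,8,8a-octahydroazulen-4-yl 4-acetoxybenzoate | O[C@H]1C[C@@](O)(C(C)C)[C@H]2[C@H](OC(=O)c3ccc(OC(C)=O)cc3)C=C(C)C(=O)C[C@]12C | intermediate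
23 | (1S,3R,3aR,4R,8aS)-1-acetoxy-3-hydroxy-6,8a-dimethyl-7-oxo-3-(propan-2-yl)-1,2,3,3a,4,7,8,8a-octahydroazulen-4-yl 4-acetoxybenzoate | CC(=O)O[C@H]1C[C@@](O)(C(C)C)[C@H]2[C@H](OC(=O)c3ccc(OC(C)=O)cc3)C=C(C)C(=O)C[C@]12C | intermediate
24 | (1S,3R,3aR,4R,8aS)-1-acetoxy-3-hydroxy-6,8a-dimethyl-7-oxo-3-(propan-2-yl)-1,2,3,3a,4,7,8,8a-octahydroazulen-4-yl 4-hydroxybenzoate | CC(=O)O[C@H]1C[C@@](O)(C(C)C)[C@H]2[C@H](OC(=O)c3ccc(O)cc3)C=C(C)C(=O)C[C@]12C | target

Total step count: 15.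
Longest linear sequence: 14 steps (steps 1, 2 and 4–15, from 1 to 24); the branch from 4 joins at step 4.

Steps most likely to fail

1. Step 12. The vinyllithium may be quenched by proton transfer from C-10 of the lactone (enolisation) instead of adding to the carbonyl, t-BuLi may attack the lactone before exchange is complete, or a silyl group may migrate to the new C-6 alkoxide. The fallback replaces acyl substitution by an organolithium with aldehyde addition by an organochromium. From 16, aminolysis of the lactone with Me(MeO)NH·HCl/Me3Al would give the hydroxy Weinreb amide F1. Steglich esterification of its C-6 hydroxyl with 20 would give the ester F2, and reduction of the amide with the Schwartz reagent would give the aldehyde F3. An intramolecular Nozaki–Hiyama–Kishi reaction (CrCl2, NiCl2 cat., DMSO/THF) would then form C8–C9 as the allylic alcohol F4 (C-9 epimers), and Dess–Martin oxidation would give 21, which re-enters the route at the HF·pyridine stage of step 13.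

2. Step 4. The cyclopentadienyl silyl ethers may isomerise by 1,5-hydrogen shift or dimerise before they react, and facial control by the catalyst may be poor. The fallback uses a removable auxiliary and a separation instead of catalyst control. From 4, acid-catalysed alkoxy exchange with (1R,2S,5R)-menthol (TsOH, toluene, ethanol distilled off) would give the menthyl vinylogous ester F5. Its lithium enolate (LDA, THF, −78 °C) should add to 3 through a Zimmerman–Traxler transition state to give the anti aldols as two diastereomers, from which the (5R,1′S)-isomer F6 would be separated by chromatography or crystallisation. F6 under the conditions of step 5 would release the menthol and give 9.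

3. Step 9. Addition of the copper–boryl species to the hindered, fully substituted β-carbon may be slow, and the basic medium may trigger γ-deprotonation at C-5 followed by β-elimination of the lactone carboxylate. The fallback uses an oxygen nucleophile on the open-chain ester, where O-6 is not a leaving group, followed by reductive C–O cleavage. From 11, nucleophilic epoxidation (t-BuOOH, DBU, CH2Cl2) on the face anti to the C-5 side chain would give the epoxy ketone F7. SmI2 (THF/MeOH, −78 °C) would cleave the Cα–O bond to the β-hydroxy ketone F8, and PPTS-catalysed lactonisation would then give 14.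

Further compounds
F1 | step 12 | 2-[(1S,2S,4R,5R)-5-[(1S,2Z)-1-hydroxy-3-iodobut-2-en-1-yl]-1-methyl-4-(propan-2-yl)-2,4-bis(triethylsilyloxy)cyclopentyl]-N-methoxy-N-methylacetamide | CC(C)[C@]1(O[Si](CC)(CC)CC)C[C@H](O[Si](CC)(CC)CC)[C@@](C)(CC(=O)N(C)OC)[C@@H]1[C@H](O)/C=C(/C)I
F2 | step 12 | (1S,2Z)-3-iodo-1-[(1R,2S,3S,5R)-2-[2-(methoxy(methyl)amino)-2-oxoethyl]-2-methyl-5-(propan-2-yl)-3,5-bis(triethylsilyloxy)cyclopentyl]but-2-en-1-yl 4-acetoxybenzoate | CC(C)[C@]1(O[Si](CC)(CC)CC)C[C@H](O[Si](CC)(CC)CC)[C@@](C)(CC(=O)N(C)OC)[C@@H]1[C@H](OC(=O)c2ccc(OC(C)=O)cc2)/C=C(/C)I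
F3 | step 12 | aldehyde from F2 (CH2CHO on C-1 in place of the Weinreb amide) | CC(C)[C@]1(O[Si](CC)(CC)CC)C[C@H](O[Si](CC)(CC)CC)[C@@](C)(CC=O)[C@@H]1[C@H](OC(=O)c2ccc(OC(C)=O)cc2)/C=C(/C)I
F4 | step 12 | (1S,3R,3aR,4R,8aS)-7-hydroxy-6,8a-dimethyl-3-(propan-2-yl)-1,3-bis(triethylsilyloxy)-1,2,3,3a,4,7,8,8a-octahydroazulen-4-yl 4-acetoxybenzoate, C-7 (azulene numbering) epimers | CC[Si](CC)(CC)O[C@H]1C[C@@](O[Si](CC)(CC)CC)(C(C)C)[C@H]2[C@H](OC(=O)c3ccc(OC(C)=O)cc3)C=C(C)C(O)C[C@]12C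
F5 | step 4 | 3-{[(1R,2S,5R)-5-methyl-2-(propan-2-yl)cyclohexyl]oxy}cyclopent-2-en-1-one | CC(C)[C@@H]1CC[C@@H](C)C[C@H]1OC1=CC(=O)CC1
F6 | step 4 | (5R)-5-[(1S,2Z)-1-hydroxy-3-iodobut-2-en-1-yl]-3-{[(1R,2S,5R)-5-methyl-2-(propan-2-yl)cyclohexyl]oxy}cyclopent-2-en-1-one | CC(C)[C@@H]1CC[C@@H](C)C[C@H]1OC1=CC(=O)[C@H](C1)[C@H](O)/C=C(/C)I
F7 | step 9 | C3–C4 α-epoxide of 11 (epoxide oxygen anti to the C-5 side chain) | CC(C)[C@]12O[C@H]1C(=O)[C@@](C)(CC(=O)OC)[C@@H]2[C@H](O)/C=C(/C)I
F8 | step 9 | methyl ester of the open form of 14: 4α-hydroxy-4-isopropyl cyclopentanone bearing CH2CO2Me on C-1 and the free C-6 carbinol | CC(C)[C@]1(O)CC(=O)[C@@](C)(CC(=O)OC)[C@@H]1[C@H](O)/C=C(/C)I
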